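**Retrosynthetic overview**
- The oxirane is the only ring made and it is closed last: Sharpless epoxidation of a 2‑aryl allylic alcohol, with acetylation in the same flask.
- The aryl–C(sp2) bond is made in the penultimate step by Stille coupling of a fully acylated aryl iodide (23 heavy atoms) with 2‑(tributylstannyl)prop‑2‑en‑1‑ol (17 heavy atoms).
- The aryl iodide comes from m‑cresol: MOM‑directed ortho‑lithiation/iodination, benzylic bromination with carboxylate displacement, then phenol angeloylation.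
- Three side branches feed in: (R)‑2‑methylbutanoic acid from tiglic acid, angeloyl chloride from angelic acid, and the stannane from propargyl acetate.
- The benzene ring is bought (m‑cresol).

Assumption: the SMILES is read literally as the (Z)‑2‑methylbut‑2‑enoate (angelate), the (2R)‑2‑methylbutanoate and the (R)‑oxirane.

**Step 1**
Reactants: 1 3‑methylphenol (m‑cresol)
Product: 2 1‑(methoxymethoxy)‑3‑methylbenzene
Conditions: MOMCl (1.3 eq), K2CO3 (2 eq), acetone, 0 °C → rt
Reagents that add atoms: chloromethyl methyl ether COCCl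
Why: Williamson‑type O‑alkylation (MOM protection) turns the phenol into a base‑stable acetal that can direct the next lithiation.

**Step 2**
Reactants: 2 1‑(methoxymethoxy)‑3‑methylbenzene
Product: 4 1‑iodo‑2‑(methoxymethoxy)‑4‑methylbenzene, via aryllithium 3 (not isolated)
Conditions: n‑BuLi (1.2 eq), TMEDA (1.2 eq), Et2O, 0 °C → rt, 2 h; then I2 (1.3 eq), THF, −78 °C → rt
Reagents that add atoms: iodine II
Why: Directed ortho‑metalation, in which the MOM oxygens deliver the base to the less hindered ortho position (C6, para to the methyl; C2 is flanked by the methyl), followed by iodinolysis of the aryllithium.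

**Step 3**
Reactants: 5 (E)‑2‑methylbut‑2‑enoic acid (tiglic acid)
Product: 6 (2R)‑2‑methylbutanoic acid
Conditions: H2 (4 atm), Ru(OAc)2[(R)‑H8‑BINAP] (0.5 mol%), MeOH, 20 °C
Reagents that add atoms: none
Why: Noyori‑type asymmetric hydrogenation of a carboxylate‑bound α,β‑unsaturated acid, in which the (R)‑ligand sets the (R) centre at C2 (from memory the (S)‑ligand gives the (S) acid in about 97% ee; confirm the sense by chiral GC).

**Step 4**
Reactants: 4 1‑iodo‑2‑(methoxymethoxy)‑4‑methylbenzene, 6 (2R)‑2‑methylbutanoic acid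
Product: 9 [4‑iodo‑3‑(methoxymethoxy)phenyl]methyl (2R)‑2‑methylbutanoate, via benzylic bromide 7 (not isolated), via cesium carboxylate 8 (not isolated)
Conditions: NBS (1.05 eq), AIBN (5 mol%), PhCF3, 85 °C; filter, evaporate; then 6 (1.2 eq) premixed with Cs2CO3 (1.2 eq), DMF, rt
Reagents that add atoms: none
Why: Wohl–Ziegler radical bromination of the benzylic methyl, then SN2 displacement of the primary benzylic bromide by the cesium carboxylate, which leaves the α‑stereocentre of the acid untouched.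

**Step 5**
Reactants: 9 [4‑iodo‑3‑(methoxymethoxy)phenyl]methyl (2R)‑2‑methylbutanoate
Product: 10 (3‑hydroxy‑4‑iodophenyl)methyl (2R)‑2‑methylbutanoate
Conditions: ZnBr2 (1 eq), n‑PrSH (2 eq), CH2Cl2, 0 °C → rt, 15 min
Reagents that add atoms: none
Why: Lewis‑acid‑assisted acetal cleavage with thiol capture of the methoxymethyl cation frees the phenol without touching the alkyl ester or the aryl iodide.

**Step 6**
Reactants: 11 (Z)‑2‑methylbut‑2‑enoic acid (angelic acid)
Product: 13 (Z)‑2‑methylbut‑2‑enoyl chloride (angeloyl chloride), via potassium angelate 12 (not isolated)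
Conditions: KOH (1.0 eq), MeOH, evaporate and dry in vacuo; then (COCl)2 (1.0 eq), DMF (cat.), Et2O, 0 °C; used as an ethereal stock solution
Reagents that add atoms: oxalyl chloride ClC(=O)C(=O)Cl
Why: Acyl chloride formation from the carboxylate salt at 0 °C generates no free HCl, so the Z (angelate) double bond does not isomerise to the E (tiglate) form.

**Step 7**
Reactants: 10 (3‑hydroxy‑4‑iodophenyl)methyl (2R)‑2‑methylbutanoate, 13 (Z)‑2‑methylbut‑2‑enoyl chloride
Product: 15 [4‑iodo‑3‑[(Z)‑2‑methylbut‑2‑enoyl]oxyphenyl]methyl (2R)‑2‑methylbutanoate, via sodium phenoxide 14 (not isolated)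
Conditions: NaH (1.05 eq), THF, 0 °C; then 13 (1.2 eq), −20 → 0 °C
Reagents that add atoms: none
Why: O‑acylation of the preformed phenoxide by the acid chloride under amine‑free conditions avoids the vinylketene and conjugate‑addition pathways that would scramble the angelate geometry.

**Step 8**
Reactants: 16 prop‑2‑yn‑1‑yl acetate (propargyl acetate)
Product: 17 2‑(tributylstannyl)prop‑2‑en‑1‑yl acetate
Conditions: Bu3SnH (1.5 eq), Mo(CO)3(CNt‑Bu)3 (2 mol%), hydroquinone (10 mol%), THF, 55 °C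
Reagents that add atoms: tributyltin hydride CCCC[SnH](CCCC)CCCC
Why: Molybdenum‑catalysed hydrostannation of the terminal alkyne places tin on the internal (α) carbon next to the propargylic oxygen.

**Step 9**
Reactants: 17 2‑(tributylstannyl)prop‑2‑en‑1‑yl acetate
Product: 18 2‑(tributylstannyl)prop‑2‑en‑1‑ol
Conditions: K2CO3 (0.2 eq), MeOH, 0 °C → rt
Reagents that add atoms: none
Why: Base‑catalysed transesterification (methanolysis) removes the acetate, and the vinyl–tin bond is stable to carbonate.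

**Step 10**
Reactants: 15 [4‑iodo‑3‑[(Z)‑2‑methylbut‑2‑enoyl]oxyphenyl]methyl (2R)‑2‑methylbutanoate, 18 2‑(tributylstannyl)prop‑2‑en‑1‑ol (1.2 eq)
Product: 19 [4‑(3‑hydroxyprop‑1‑en‑2‑yl)‑3‑[(Z)‑2‑methylbut‑2‑enoyl]oxyphenyl]methyl (2R)‑2‑methylbutanoate
Conditions: Pd2(dba)3 (2.5 mol%), AsPh3 (20 mol%), CuI (10 mol%), NMP, 45 °C, degassed
Reagents that add atoms: none
Why: Stille cross‑coupling with the copper effect joins the aryl C–I and vinyl C–Sn carbons under neutral conditions, so no base is present to cleave the aryl angelate.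

**Step 11**
Reactants: 19 [4‑(3‑hydroxyprop‑1‑en‑2‑yl)‑3‑[(Z)‑2‑methylbut‑2‑enoyl]oxyphenyl]methyl (2R)‑2‑methylbutanoate
Product: 21 [4‑[(2R)‑2‑(acetyloxymethyl)oxiran‑2‑yl]‑3‑[(Z)‑2‑methylbut‑2‑enoyl]oxyphenyl]methyl (2R)‑2‑methylbutanoate (target), via epoxy alcohol 20 (not isolated)
Conditions: Ti(Oi‑Pr)4 (10 mol%), L‑(+)‑diisopropyl tartrate (14 mol%), t‑BuOOH (2 eq, in decane), 4 Å MS, CH2Cl2, −20 °C; then P(OMe)3 (1 eq), −20 °C; then Et3N, Ac2O, DMAP (5 mol%), −20 → 0 °C
Reagents that add atoms: tert‑butyl hydroperoxide CC(C)(C)OO; acetic anhydride CC(=O)OC(C)=O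
Why: Sharpless asymmetric epoxidation, in which Ti/L‑(+)‑tartrate delivers oxygen to the face giving the (S)‑epoxy alcohol (the same sense as L‑(+)‑tartrate giving (2S) epoxy alcohols from simple allylic alcohols), and acetylation in the flask gives the acetate, whose descriptor becomes R only through the CIP priority change.

**Compound list**
1 | 3‑methylphenol (m‑cresol) | Cc1cccc(O)c1 | starting material
2 | 1‑(methoxymethoxy)‑3‑methylbenzene | COCOc1cccc(C)c1 | intermediate
3 | [2‑(methoxymethoxy)‑4‑methylphenyl]lithium | COCOc1cc(C)ccc1[Li] | intermediate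
4 | 1‑iodo‑2‑(methoxymethoxy)‑4‑methylbenzene | COCOc1cc(C)ccc1I | intermediate
5 | (E)‑2‑methylbut‑2‑enoic acid (tiglic acid) | C/C=C(\C)C(=O)O | starting material
6 | (2R)‑2‑methylbutanoic acid | OC(=O)[C@H](C)CC | intermediate
7 | 4‑(bromomethyl)‑1‑iodo‑2‑(methoxymethoxy)benzene | COCOc1cc(CBr)ccc1I | intermediate
8 | cesium (2R)‑2‑methylbutanoate | [Cs+].[O-]C(=O)[C@H](C)CC | intermediate
9 | [4‑iodo‑3‑(methoxymethoxy)phenyl]methyl (2R)‑2‑methylbutanoate | COCOc1cc(COC(=O)[C@H](C)CC)ccc1I | intermediate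
10 | (3‑hydroxy‑4‑iodophenyl)methyl (2R)‑2‑methylbutanoate | Oc1cc(COC(=O)[C@H](C)CC)ccc1I | intermediate
11 | (Z)‑2‑methylbut‑2‑enoic acid (angelic acid) | C/C=C(/C)C(=O)O | starting material
12 | potassium (Z)‑2‑methylbut‑2‑enoate | C/C=C(/C)C(=O)[O-].[K+] | intermediate
13 | (Z)‑2‑methylbut‑2‑enoyl chloride | C/C=C(/C)C(=O)Cl | intermediate
14 | sodium 2‑iodo‑5‑[[(2R)‑2‑methylbutanoyl]oxymethyl]phenoxide | [Na+].[O-]c1cc(COC(=O)[C@H](C)CC)ccc1I | intermediate
15 | [4‑iodo‑3‑[(Z)‑2‑methylbut‑2‑enoyl]oxyphenyl]methyl (2R)‑2‑methylbutanoate | C/C=C(/C)C(=O)Oc1cc(COC(=O)[C@H](C)CC)ccc1I | intermediate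
16 | prop‑2‑yn‑1‑yl acetate | C#CCOC(C)=O | starting material
17 | 2‑(tributylstannyl)prop‑2‑en‑1‑yl acetate | CCCC[Sn](CCCC)(CCCC)C(=C)COC(C)=O | intermediate
18 | 2‑(tributylstannyl)prop‑2‑en‑1‑ol | CCCC[Sn](CCCC)(CCCC)C(=C)CO | intermediate
19 | [4‑(3‑hydroxyprop‑1‑en‑2‑yl)‑3‑[(Z)‑2‑methylbut‑2‑enoyl]oxyphenyl]methyl (2R)‑2‑methylbutanoate | C/C=C(/C)C(=O)Oc1cc(COC(=O)[C@H](C)CC)ccc1C(=C)CO | intermediate
20 | [4‑[(2S)‑2‑(hydroxymethyl)oxiran‑2‑yl]‑3‑[(Z)‑2‑methylbut‑2‑enoyl]oxyphenyl]methyl (2R)‑2‑methylbutanoate | C/C=C(/C)C(=O)Oc1cc(COC(=O)[C@H](C)CC)ccc1[C@]1(CO)CO1 | intermediate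
21 | [4‑[(2R)‑2‑(acetyloxymethyl)oxiran‑2‑yl]‑3‑[(Z)‑2‑methylbut‑2‑enoyl]oxyphenyl]methyl (2R)‑2‑methylbutanoate | C/C=C(/C)C(=O)Oc1cc(COC(=O)[C@H](C)CC)ccc1[C@]1(COC(C)=O)CO1 | target

**Totals**
Total step count: 11.
Longest linear sequence: 7 (steps 1, 2, 4, 5, 7, 10, 11). The side branches are step 3, step 6 and steps 8–9.

**Three steps most likely to fail**

Step 4. NBS may brominate the ring para to the acetal oxygen, or HBr may strip the MOM group. The fallback sets out from 4 and comes back at 10, replacing the acetal by an electron‑poor aryl acetate before the radical step. Compound 4 is cleaved with HCl/MeOH to 2‑iodo‑5‑methylphenol F1, which is acetylated (Ac2O, pyridine) to 2‑iodo‑5‑methylphenyl acetate F2. NBS/AIBN then gives 5‑(bromomethyl)‑2‑iodophenyl acetate F3, and cesium salt 8 in DMF gives (3‑acetyloxy‑4‑iodophenyl)methyl (2R)‑2‑methylbutanoate F4. Pyrrolidine in CH2Cl2 at 0 °C removes only the aryl acetate by aminolysis and gives 10.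

Step 10. The α‑substituted vinylstannane transmetalates slowly, the aryl‑Pd species could cyclise onto the ortho angelate (Heck), and the product could suffer an aryl‑to‑alkyl angeloyl shift. The fallback sets out from 10 and comes back at 19, coupling before the angelate is on. Iodophenol 10 and stannane 18 are coupled under the same Pd/AsPh3/CuI conditions to give [3‑hydroxy‑4‑(3‑hydroxyprop‑1‑en‑2‑yl)phenyl]methyl (2R)‑2‑methylbutanoate F5. The phenol alone is then acylated with 13 and K2CO3 in acetone at −10 °C, relying on the pKa gap between the phenol and the allylic alcohol, to give 19.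

Step 11. The ee for a 2‑aryl allylic alcohol is uncertain, titanium may open the 2‑aryl glycidol, and the angeloyl group may shift to the free alcohol. Any shortfall in ee shows up as an epoxide epimer that ordinary chromatography will probably not remove. The fallback sets out from 19 and comes back at 21, giving up reagent control in favour of separation. Compound 19 is acetylated (Ac2O, pyridine) to [4‑(3‑acetyloxyprop‑1‑en‑2‑yl)‑3‑[(Z)‑2‑methylbut‑2‑enoyl]oxyphenyl]methyl (2R)‑2‑methylbutanoate F6. mCPBA/NaHCO3 in CH2Cl2 epoxidises only the 1,1‑disubstituted styrene‑type alkene (the enoate is inert) and gives 21 together with [4‑[(2S)‑2‑(acetyloxymethyl)oxiran‑2‑yl]‑3‑[(Z)‑2‑methylbut‑2‑enoyl]oxyphenyl]methyl (2R)‑2‑methylbutanoate F7 in about 1:1 ratio. The two are diastereomers and are separated by preparative HPLC on a chiral stationary phase to give 21.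

**Further compounds**
F1 | step 4 | 2‑iodo‑5‑methylphenol | Cc1ccc(I)c(O)c1
F2 | step 4 | 2‑iodo‑5‑methylphenyl acetate | CC(=O)Oc1cc(C)ccc1I
F3 | step 4 | 5‑(bromomethyl)‑2‑iodophenyl acetate | CC(=O)Oc1cc(CBr)ccc1I
F4 | step 4 | (3‑acetyloxy‑4‑iodophenyl)methyl (2R)‑2‑methylbutanoate | CC(=O)Oc1cc(COC(=O)[C@H](C)CC)ccc1I
F5 | step 10 | [3‑hydroxy‑4‑(3‑hydroxyprop‑1‑en‑2‑yl)phenyl]methyl (2R)‑2‑methylbutanoate | Oc1cc(COC(=O)[C@H](C)CC)ccc1C(=C)CO
F6 | step 11 | [4‑(3‑acetyloxyprop‑1‑en‑2‑yl)‑3‑[(Z)‑2‑methylbut‑2‑enoyl]oxyphenyl]methyl (2R)‑2‑methylbutanoate | C/C=C(/C)C(=O)Oc1cc(COC(=O)[C@H](C)CC)ccc1C(=C)COC(C)=O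
F7 | step 11 | [4‑[(2S)‑2‑(acetyloxymethyl)oxiran‑2‑yl]‑3‑[(Z)‑2‑methylbut‑2‑enoyl]oxyphenyl]methyl (2R)‑2‑methylbutanoate | C/C=C(/C)C(=O)Oc1cc(COC(=O)[C@H](C)CC)ccc1[C@@]1(COC(C)=O)CO1
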